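The chroman is cut at the two bonds that join ring A to the pyran ring, O1–C8a and C4a–C4. Because C8a and C4a are ortho neighbours on ring A, they are treated as the two carbons of 3,5-dimethoxybenzyne; the methoxy group next to C4a (the later C5 oxygen) steers an oxygen nucleophile to C8a and leaves the carbanion at C4a. The precursor is an acyclic δ-hydroxy enoate that already carries C2 and C3, set by a Brown allylboration. In one operation its alkoxide adds to the aryne and the aryl anion closes the pyran ring by 6-exo Michael addition, which sets C4. Ester-to-isobutyl conversion, fourfold formylation and demethylation follow.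

Key step: step 6

Assumption: the (+)-Ipc2BOMe series (from (−)-α-pinene) is taken to deliver the allyl unit to the Re face of aryl aldehydes, as in Brown allylations and crotylations. Chroman numbering (O1, C2–C4, C4a, C5–C8, C8a) is used; ring A is the benzo ring and ring B the aryl group at C2.

Step 1
Reactants: 1 3,5-dimethoxyphenol
Product: 2 3,5-dimethoxyphenyl N-(propan-2-yl)carbamate
Conditions: i-PrNCO, Et3N (cat.), CH2Cl2, rt
Reagents that add atoms: isopropyl isocyanate, CC(C)N=C=O
Why: Base-catalysed addition of the phenol across the isocyanate (carbamoylation) installs an N-monoalkyl carbamate that directs ortho-metalation in step 2 and is cleaved under mild conditions in step 3.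

Step 2
Reactants: 2 3,5-dimethoxyphenyl N-(propan-2-yl)carbamate
Product: 6 3,5-dimethoxy-2-(trimethylsilyl)phenyl N-(propan-2-yl)carbamate, via N-silyl carbamate 3 (not isolated), via aryllithium 4 (not isolated), via bis-silyl carbamate 5 (not isolated)
Conditions: TBSOTf, TMEDA, Et2O, 0 °C → rt; n-BuLi, TMEDA, −78 °C; TMSCl, −78 °C → rt; aq. NaHSO4
Reagents that add atoms: chlorotrimethylsilane, C[Si](C)(C)Cl
Why: Directed ortho-metalation: silylation of the carbamate nitrogen in situ removes the acidic N–H, n-BuLi/TMEDA then lithiates the position between the carbamate and a methoxy group (doubly activated), TMSCl traps the aryllithium at carbon and the N–Si bond is hydrolysed on work-up.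

Step 3
Reactants: 6 3,5-dimethoxy-2-(trimethylsilyl)phenyl N-(propan-2-yl)carbamate
Product: 8 3,5-dimethoxy-2-(trimethylsilyl)phenyl trifluoromethanesulfonate, via silylphenol 7 (not isolated)
Conditions: DBU, Et2NH, MeCN, 40 °C; then PhNTf2, rt
Reagents that add atoms: N-phenylbis(trifluoromethanesulfonimide), O=S(=O)(N(c1ccccc1)S(=O)(=O)C(F)(F)F)C(F)(F)F
Why: DBU and Et2NH cleave the N–H carbamate through loss of isopropyl isocyanate, which is trapped as the urea, and the phenoxide released is triflated in the same flask by PhNTf2 to give the ortho-silyl aryl triflate (Kobayashi-type aryne precursor).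

Step 4
Reactants: 9 2,4,6-trimethoxybenzaldehyde; 10 (E)-4-methylpent-2-ene; 11 (+)-B-methoxydiisopinocampheylborane
Product: 15 (1R,2R)-2-(propan-2-yl)-1-(2,4,6-trimethoxyphenyl)but-3-en-1-ol, via E-allylpotassium 12 (not isolated), via allylborane 13 (not isolated), via borinate adduct 14 (not isolated)
Conditions: 10, n-BuLi, KOt-Bu, THF, −78 → −45 °C; 11, −78 °C; BF3·OEt2, −78 °C; 9, −78 °C; then NaOH, H2O2, rt
Reagents that add atoms: none
Why: Brown asymmetric allylboration in its γ-substituted (crotyl-type) form: Schlosser metalation of the methyl group of 10 keeps the E geometry, transfer to boron gives 13, and addition to 9 through a closed chair (Zimmerman–Traxler) transition state turns the E geometry into the anti (1R,2R) relationship while the isopinocampheyl groups of the (−)-α-pinene series direct the allyl unit to the Re face of the aldehyde.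

Step 5
Reactants: 15 (1R,2R)-2-(propan-2-yl)-1-(2,4,6-trimethoxyphenyl)but-3-en-1-ol; 16 tert-butyl prop-2-enoate
Product: 17 tert-butyl (2E,4R,5R)-5-hydroxy-4-(propan-2-yl)-5-(2,4,6-trimethoxyphenyl)pent-2-enoate
Conditions: 16 (5 equiv), second-generation Hoveyda–Grubbs catalyst (H2IMes)Cl2Ru(=CH-C6H4-2-Oi-Pr) (5 mol %), CH2Cl2, 40 °C
Reagents that add atoms: none
Why: Olefin cross-metathesis between the terminal vinyl group of 15 and an excess of the electron-poor acrylate, which homodimerises only slowly, should give the conjugated E enoate as the thermodynamically preferred isomer, and the free hydroxyl group is tolerated by the ruthenium carbene.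

Step 6
Reactants: 17 tert-butyl (2E,4R,5R)-5-hydroxy-4-(propan-2-yl)-5-(2,4,6-trimethoxyphenyl)pent-2-enoate; 8 3,5-dimethoxy-2-(trimethylsilyl)phenyl trifluoromethanesulfonate
Product: 22 tert-butyl 2-[(2R,3R,4R)-5,7-dimethoxy-3-(propan-2-yl)-2-(2,4,6-trimethoxyphenyl)chroman-4-yl]acetate, via sodium alkoxide 18 (not isolated), via 3,5-dimethoxybenzyne 19 (not isolated), via aryl anion 20 (not isolated), via ester enolate 21 (not isolated)
Conditions: NaH, THF, −20 °C; then 8 (1.5 equiv), CsF, 18-crown-6, −20 °C → rt; aq. NH4Cl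
Reagents that add atoms: none
Why: Proposed new method: the pre-formed alkoxide 18 adds to aryne 19 (released from 8 by fluoride) at the aryne carbon remote from the neighbouring methoxy group (the later C8a), so that the carbanion of 20 sits next to that methoxy group (the later C4a); this carbanion then adds intramolecularly to the β-carbon of the E enoate (the later C4) to give enolate 21, which is protonated on work-up. The closest known reaction type is the annulation of arynes with 2-hydroxychalcones (phenoxide addition to the aryne, then intramolecular Michael addition of the aryl anion to give xanthenes), together with the O–H insertion of aliphatic alcohols into arynes; closing a chroman from an aliphatic alkoxide in this way has not been shown. The pyran ring closes in a 6-exo-trig mode. C4 is set under control of the existing C2 and C3 centres: in the chair-like transition state the aryl group at C2 and the isopropyl group at C3 are equatorial, the C3–H bond eclipses the enoate double bond (minimal allylic strain) and the tethered carbanion attacks from the side of C2, which leaves the CH2CO2t-Bu group equatorial and trans to the isopropyl group (4R). The step needs regioselectivity in the aryne addition, secured by the inductive effect and distortion that the adjacent methoxy group imposes on 19, and chemoselectivity for ring closure over protonation of the aryl anion, secured by the aprotic medium, the pre-formed alkoxide and a tert-butyl enoate that has no enolisable carbonyl protons and resists acyl transfer.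

Step 7
Reactants: 22 tert-butyl 2-[(2R,3R,4R)-5,7-dimethoxy-3-(propan-2-yl)-2-(2,4,6-trimethoxyphenyl)chroman-4-yl]acetate
Product: 23 1-[(2R,3R,4R)-5,7-dimethoxy-3-(propan-2-yl)-2-(2,4,6-trimethoxyphenyl)chroman-4-yl]-2-methylpropan-2-ol
Conditions: MeLi (excess), THF, −78 → 0 °C; aq. NH4Cl
Reagents that add atoms: methyllithium, [Li]C
Why: Twofold addition of methyllithium to the tert-butyl ester gives the tertiary alcohol that holds both methyl groups of the later isobutyl chain, and 22 has no other electrophilic or acidic site.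

Step 8
Reactants: 23 1-[(2R,3R,4R)-5,7-dimethoxy-3-(propan-2-yl)-2-(2,4,6-trimethoxyphenyl)chroman-4-yl]-2-methylpropan-2-ol
Product: 26 (2R,3R,4R)-5,7-dimethoxy-4-(2-methylpropyl)-3-(propan-2-yl)-2-(2,4,6-trimethoxyphenyl)chromane, via isobutenyl alkene 24 (not isolated), via methallyl alkene 25 (not isolated)
Conditions: Burgess reagent, PhMe, 60 °C; then EtOAc, H2 (1 atm), PtO2, rt
Reagents that add atoms: none
Why: Burgess dehydration of the tertiary alcohol (syn elimination of the sulfamate ester under neutral conditions that do not ionise the acid-labile C2–O1 bond) gives the alkene isomers 24 and 25, and hydrogenation of both over PtO2, which is chosen over palladium to avoid hydrogenolysis of the benzylic C2–O1 bond, gives the isobutyl group without touching a stereocentre.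

Step 9
Reactants: 26 (2R,3R,4R)-5,7-dimethoxy-4-(2-methylpropyl)-3-(propan-2-yl)-2-(2,4,6-trimethoxyphenyl)chromane
Product: 27 (2R,3R,4R)-2-(3,5-diformyl-2,4,6-trimethoxyphenyl)-5,7-dimethoxy-4-(2-methylpropyl)-3-(propan-2-yl)chromane-6,8-dicarbaldehyde
Conditions: Cl2CHOMe (excess), TiCl4, CH2Cl2, −78 → 0 °C; then H2O
Reagents that add atoms: dichloromethyl methyl ether, COC(Cl)Cl; water, O
Why: Rieche formylation: each of the four remaining aromatic C–H positions (C6 and C8 on ring A, C3′ and C5′ on ring B) is the only open site between oxygen substituents on a phloroglucinol-type ring, so repeated electrophilic substitution by the chloro(methoxy)methyl cation followed by hydrolysis should give the tetraaldehyde, and any reversible Lewis-acid opening of the C2–O1 bond can only close again to the more stable 2,3-trans ring.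

Step 10
Reactants: 27 (2R,3R,4R)-2-(3,5-diformyl-2,4,6-trimethoxyphenyl)-5,7-dimethoxy-4-(2-methylpropyl)-3-(propan-2-yl)chromane-6,8-dicarbaldehyde
Product: 28 sideroxylonal C, (2R,3R,4R)-2-(3,5-diformyl-2,4,6-trihydroxyphenyl)-5,7-dihydroxy-4-(2-methylpropyl)-3-(propan-2-yl)chromane-6,8-dicarbaldehyde
Conditions: BCl3 (excess), CH2Cl2, −78 → 0 °C; then H2O
Reagents that add atoms: none
Why: BCl3 cleaves aryl methyl ethers that lie ortho to a carbonyl group through a six-membered boron chelate, all five methoxy groups of 27 are of this kind, and the aldehydes and the three stereocentres are not affected, so hydrolysis of the borates gives the target.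

Compound list
1 | 3,5-dimethoxyphenol | COc1cc(O)cc(OC)c1 | starting material
2 | 3,5-dimethoxyphenyl N-(propan-2-yl)carbamate | COc1cc(OC)cc(OC(=O)NC(C)C)c1 | intermediate
3 | 3,5-dimethoxyphenyl N-(tert-butyldimethylsilyl)-N-(propan-2-yl)carbamate | COc1cc(OC)cc(OC(=O)N(C(C)C)[Si](C)(C)C(C)(C)C)c1 | intermediate
4 | 2-lithio derivative of 3 (lithium on the ring carbon between the carbamate oxygen and a methoxy group) | COc1cc(OC)c([Li])c(OC(=O)N(C(C)C)[Si](C)(C)C(C)(C)C)c1 | intermediate
5 | 3,5-dimethoxy-2-(trimethylsilyl)phenyl N-(tert-butyldimethylsilyl)-N-(propan-2-yl)carbamate | COc1cc(OC)c([Si](C)(C)C)c(OC(=O)N(C(C)C)[Si](C)(C)C(C)(C)C)c1 | intermediate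
6 | 3,5-dimethoxy-2-(trimethylsilyl)phenyl N-(propan-2-yl)carbamate | COc1cc(OC)c([Si](C)(C)C)c(OC(=O)NC(C)C)c1 | intermediate
7 | 3,5-dimethoxy-2-(trimethylsilyl)phenol (present as its DBU salt) | COc1cc(OC)c([Si](C)(C)C)c(O)c1 | intermediate
8 | 3,5-dimethoxy-2-(trimethylsilyl)phenyl trifluoromethanesulfonate | COc1cc(OC)c([Si](C)(C)C)c(OS(=O)(=O)C(F)(F)F)c1 | intermediate
9 | 2,4,6-trimethoxybenzaldehyde | COc1cc(OC)c(C=O)c(OC)c1 | starting material
10 | (E)-4-methylpent-2-ene | C/C=C/C(C)C | starting material
11 | (+)-B-methoxydiisopinocampheylborane, methoxybis[(1S,2R,3S,5S)-2,6,6-trimethylbicyclo[3.1.1]heptan-3-yl]borane | COB([C@H]1C[C@H]2C[C@@H]([C@@H]1C)C2(C)C)[C@H]1C[C@H]2C[C@@H]([C@@H]1C)C2(C)C | starting material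
12 | (E)-4-methylpent-2-en-1-ylpotassium | [K+].[CH2-]/C=C/C(C)C | intermediate
13 | [(E)-4-methylpent-2-en-1-yl]bis[(1S,2R,3S,5S)-2,6,6-trimethylbicyclo[3.1.1]heptan-3-yl]borane | CC(C)/C=C/CB([C@H]1C[C@H]2C[C@@H]([C@@H]1C)C2(C)C)[C@H]1C[C@H]2C[C@@H]([C@@H]1C)C2(C)C | intermediate
14 | (1R,2R)-2-(propan-2-yl)-1-(2,4,6-trimethoxyphenyl)but-3-en-1-yl bis[(1S,2R,3S,5S)-2,6,6-trimethylbicyclo[3.1.1]heptan-3-yl]borinate | B(O[C@@H](c1c(OC)cc(OC)cc1OC)[C@@H](C=C)C(C)C)([C@H]1C[C@H]2C[C@@H]([C@@H]1C)C2(C)C)[C@H]1C[C@H]2C[C@@H]([C@@H]1C)C2(C)C | intermediate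
15 | (1R,2R)-2-(propan-2-yl)-1-(2,4,6-trimethoxyphenyl)but-3-en-1-ol | O[C@@H](c1c(OC)cc(OC)cc1OC)[C@@H](C=C)C(C)C | intermediate
16 | tert-butyl prop-2-enoate (tert-butyl acrylate) | C=CC(=O)OC(C)(C)C | starting material
17 | tert-butyl (2E,4R,5R)-5-hydroxy-4-(propan-2-yl)-5-(2,4,6-trimethoxyphenyl)pent-2-enoate | O[C@@H](c1c(OC)cc(OC)cc1OC)[C@@H](/C=C/C(=O)OC(C)(C)C)C(C)C | intermediate
18 | sodium alkoxide of 17 | [Na+].[O-][C@@H](c1c(OC)cc(OC)cc1OC)[C@@H](/C=C/C(=O)OC(C)(C)C)C(C)C | intermediate
19 | 3,5-dimethoxybenzyne (3,5-dimethoxycyclohexa-1,3-dien-5-yne) | COC1=CC(OC)=CC#C1 | intermediate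
20 | sodium aryl anion: 3,5-dimethoxyphenyl ether of 17 with the carbanion on the ring carbon between the ether oxygen and a methoxy group | [Na+].COc1cc(OC)[c-]c(c1)O[C@@H](c1c(OC)cc(OC)cc1OC)[C@@H](/C=C/C(=O)OC(C)(C)C)C(C)C | intermediate
21 | sodium enolate of 22 | [Na+].CC(C)(C)OC([O-])=C[C@H]1c2c(OC)cc(OC)cc2O[C@@H](c2c(OC)cc(OC)cc2OC)[C@@H]1C(C)C | intermediate
22 | tert-butyl 2-[(2R,3R,4R)-5,7-dimethoxy-3-(propan-2-yl)-2-(2,4,6-trimethoxyphenyl)chroman-4-yl]acetate | CC(C)(C)OC(=O)C[C@H]1c2c(OC)cc(OC)cc2O[C@@H](c2c(OC)cc(OC)cc2OC)[C@@H]1C(C)C | intermediate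
23 | 1-[(2R,3R,4R)-5,7-dimethoxy-3-(propan-2-yl)-2-(2,4,6-trimethoxyphenyl)chroman-4-yl]-2-methylpropan-2-ol | CC(C)(O)C[C@H]1c2c(OC)cc(OC)cc2O[C@@H](c2c(OC)cc(OC)cc2OC)[C@@H]1C(C)C | intermediate
24 | (2R,3R,4R)-5,7-dimethoxy-4-(2-methylprop-1-en-1-yl)-3-(propan-2-yl)-2-(2,4,6-trimethoxyphenyl)chromane | CC(C)=C[C@H]1c2c(OC)cc(OC)cc2O[C@@H](c2c(OC)cc(OC)cc2OC)[C@@H]1C(C)C | intermediate
25 | (2R,3R,4R)-5,7-dimethoxy-4-(2-methylprop-2-en-1-yl)-3-(propan-2-yl)-2-(2,4,6-trimethoxyphenyl)chromane | C=C(C)C[C@H]1c2c(OC)cc(OC)cc2O[C@@H](c2c(OC)cc(OC)cc2OC)[C@@H]1C(C)C | intermediate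
26 | (2R,3R,4R)-5,7-dimethoxy-4-(2-methylpropyl)-3-(propan-2-yl)-2-(2,4,6-trimethoxyphenyl)chromane | CC(C)C[C@H]1c2c(OC)cc(OC)cc2O[C@@H](c2c(OC)cc(OC)cc2OC)[C@@H]1C(C)C | intermediate
27 | (2R,3R,4R)-2-(3,5-diformyl-2,4,6-trimethoxyphenyl)-5,7-dimethoxy-4-(2-methylpropyl)-3-(propan-2-yl)chromane-6,8-dicarbaldehyde | CC(C)C[C@H]1c2c(OC)c(C=O)c(OC)c(C=O)c2O[C@@H](c2c(OC)c(C=O)c(OC)c(C=O)c2OC)[C@@H]1C(C)C | intermediate
28 | sideroxylonal C, (2R,3R,4R)-2-(3,5-diformyl-2,4,6-trihydroxyphenyl)-5,7-dihydroxy-4-(2-methylpropyl)-3-(propan-2-yl)chromane-6,8-dicarbaldehyde (all-trans) | CC(C)C[C@H]1c2c(O)c(C=O)c(O)c(C=O)c2O[C@@H](c2c(O)c(C=O)c(O)c(C=O)c2O)[C@@H]1C(C)C | target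

Total step count: 10 (three for the aryne precursor, seven on the main line).
Longest linear sequence: 8 steps (steps 1, 2, 3, 6, 7, 8, 9, 10, from 3,5-dimethoxyphenol).

Steps most likely to fail

Step 6 (proposed new method). The aryl anion may be protonated before it cyclises, or the alkoxide may fragment or isomerise the enoate before it meets the aryne. The fallback sets out from 17 and 8 and comes back at 22; it separates the two bond formations and uses known reactions. Without NaH, under the neutral conditions known for O–H insertion of aliphatic alcohols into arynes (KF, 18-crown-6, THF, −20 °C), 17 and 8 should give the aryl ether tert-butyl (2E,4R,5R)-5-(3,5-dimethoxyphenoxy)-4-(propan-2-yl)-5-(2,4,6-trimethoxyphenyl)pent-2-enoate F1. The electron-rich phenoxy ring of F1, whose two ortho positions are equivalent, is then closed onto the enoate by a Lewis-acid-catalysed intramolecular Friedel–Crafts conjugate addition (Sc(OTf)3, CH2Cl2/hexafluoroisopropanol, rt). The same chair-like preference for equatorial substituents is expected to give 22.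

Step 9. Fourfold substitution may stall as each formyl group deactivates its ring, and TiCl4 may ionise the C2–O1 bond and lead to elimination towards C3. The fallback sets out from 26 and comes back at 28, reversing the order of the last two operations. Exhaustive demethylation (BBr3, CH2Cl2, −78 → 0 °C) gives the pentaphenol (2R,3R,4R)-4-(2-methylpropyl)-3-(propan-2-yl)-2-(2,4,6-trihydroxyphenyl)chromane-5,7-diol F2. Its two free phloroglucinol rings are then formylated four times under Vilsmeier–Haack conditions (POCl3, DMF, MeCN, 0 °C → rt; aqueous hydrolysis), which need no strong Lewis acid and give 28 directly, so that 27 is bypassed.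

Step 5. Metathesis at the hindered, allylically branched vinyl group may be slower than catalyst decomposition and acrylate dimerisation. The fallback sets out from 15 and comes back at 17. Oxidative cleavage of the vinyl group (OsO4 cat., NaIO4, 2,6-lutidine, dioxane/H2O) gives (2S,3R)-3-hydroxy-2-(propan-2-yl)-3-(2,4,6-trimethoxyphenyl)propanal F3, which is used crude. Wittig olefination with the stabilised ylide tert-butyl (triphenylphosphoranylidene)acetate (CH2Cl2, rt) then gives the E enoate 17.

Further compounds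
F1 | step 6 | tert-butyl (2E,4R,5R)-5-(3,5-dimethoxyphenoxy)-4-(propan-2-yl)-5-(2,4,6-trimethoxyphenyl)pent-2-enoate | COc1cc(OC)cc(c1)O[C@@H](c1c(OC)cc(OC)cc1OC)[C@@H](/C=C/C(=O)OC(C)(C)C)C(C)C
F2 | step 9 | (2R,3R,4R)-4-(2-methylpropyl)-3-(propan-2-yl)-2-(2,4,6-trihydroxyphenyl)chromane-5,7-diol | CC(C)C[C@H]1c2c(O)cc(O)cc2O[C@@H](c2c(O)cc(O)cc2O)[C@@H]1C(C)C
F3 | step 5 | (2S,3R)-3-hydroxy-2-(propan-2-yl)-3-(2,4,6-trimethoxyphenyl)propanal | O[C@@H](c1c(OC)cc(OC)cc1OC)[C@@H](C=O)C(C)C
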